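**Retrosynthetic overview**
1. Feature: C10, shared by rings A and B, is buried between the quaternary carbons C5 and C9. Its neighbour C1 is a bare CH2 bonded to the carbonyl carbon C2. Ring A (C1-C2-C3-C4-C5-C10) is therefore cut at C1-C2, giving an acyl radical on C3 and a C10=C1H2 methylene on a bicyclo[3.3.1]nonane (ring B plus ring C = C3-C4-C5-C10-C9-C20).
2. The selenoester carbon C2 comes from one-carbon homologation of a C3 ketone, which comes from a C3=C4 alkene. Me18 (C4) and the acyl group (C3) are set by equilibration. C1 is put on C10 (MeLi, then dehydration) while C4 is still sp2, because afterwards the axial Me17 and Me18 cover both faces of C10.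
3. Ring C comes from a gold-catalysed 6-endo-dig closure (C4-C5) of the C10 enol silane onto a but-2-ynyl arm on C9. The C6 oxygen comes from nucleophilic epoxidation and SmI2 cleavage on the enone.
4. C9 comes from two alpha-prime alkylations of (R)-2,5-dimethylcyclohexenone (from (R)-pulegone): first the complete C11-C16 iodide (C13 from a Sharpless epoxidation, carbons from but-3-yn-1-ol), then 1-bromobut-2-yne anti to Me17.
5. Ring order: ring B (pulegone), ring C (step 17), ring A and the ketone bridge (step 27).

Key step: step 27

Remark on numbering: atom numbers are those of the target. C2 is the ketone carbon, C1 its CH2, C3 the bridgehead CH next to C2, C4 is CHMe18, C5 is CMe19, C6 is CHOAc, C7 is CH2, C8 is CHMe17, C9 is the quaternary carbon bearing C11-C16, C10 is the bridgehead CH, and C20 is the CH2 between C9 and C3. "Exo" means the side of the C10 bridge; "endo" means the side facing the other six-membered ring.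
Assumption: the small share of the wrong C13 enantiomer left by the tartrate-controlled epoxidation becomes a diastereomer after step 13 and is removed there by chromatography.

**Step 1**
Reactants: 1 (R)-pulegone
Product: 2 pulegone oxide (both configurations at the spiro carbon)
Conditions: 30% H2O2, NaOH (cat.), MeOH, 0 → 23 °C
Reagents that add atoms: hydrogen peroxide, OO
Why: Weitz-Scheffer nucleophilic epoxidation of the enone; the new spiro centre is lost again in step 2 and C8 (the later Me17 carbon) is not touched.

**Step 2**
Reactants: 2 pulegone oxide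
Product: 3 (5R)-5-methyl-2-(phenylsulfanyl)cyclohexan-1-one (both C2 epimers)
Conditions: PhSNa, THF, 66 °C; H2O
Reagents that add atoms: sodium benzenethiolate, [Na+].[S-]c1ccccc1
Why: The thiolate opens the epoxide at the carbon alpha to the ketone and the tertiary alkoxide fragments by a retro-aldol reaction with loss of acetone, which leaves sulfur on the carbon that becomes C5 (its configuration is of no consequence).

**Step 3**
Reactants: 3 (5R)-5-methyl-2-(phenylsulfanyl)cyclohexan-1-one
Product: 5 (5R)-2,5-dimethyl-2-(phenylsulfanyl)cyclohexan-1-one (both C2 epimers), via sodium enolate 4 (not isolated)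
Conditions: NaH, THF-DMF, 0 °C; MeI, 23 °C
Reagents that add atoms: iodomethane, C[I]
Why: Under equilibrating conditions the sulfur-stabilised enolate forms and its C-alkylation (enolate alkylation) puts Me19 on the later C5, a centre that is flattened in step 4.

**Step 4**
Reactants: 5 (5R)-2,5-dimethyl-2-(phenylsulfanyl)cyclohexan-1-one
Product: 7 (5R)-2,5-dimethylcyclohex-2-en-1-one, via sulfoxide 6 (not isolated)
Conditions: mCPBA, CH2Cl2, −78 °C; then toluene, 110 °C
Reagents that add atoms: none
Why: Sulfide oxidation and thermal syn elimination of the sulfoxide toward the ring CH2 give the conjugated endocyclic enone without touching the C8 stereocentre.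

**Step 5**
Reactants: 8 but-3-yn-1-ol
Product: 9 tert-butyl(but-3-ynyloxy)dimethylsilane
Conditions: TBSCl, imidazole, DMF, 23 °C
Reagents that add atoms: tert-butyl(chloro)dimethylsilane, CC(C)(C)[Si](C)(C)Cl
Why: Silyl ether protection keeps the hydroxyl group on the later C11 out of the organoaluminium chemistry.

**Step 6**
Reactants: 9 tert-butyl(but-3-ynyloxy)dimethylsilane
Product: 12 (E)-5-(tert-butyldimethylsilyloxy)-3-methylpent-2-en-1-ol, via alkenylalane 10 (not isolated), via lithium alanate 11 (not isolated)
Conditions: Me3Al, Cp2ZrCl2 (20 mol %), CH2Cl2, 0 → 23 °C; n-BuLi, THF, −78 °C; (CH2O)n, 23 °C; aqueous work-up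
Reagents that add atoms: trimethylaluminium, C[Al](C)C; formaldehyde (from paraformaldehyde), C=O
Why: Negishi carboalumination adds methyl (C16) and aluminium syn across the alkyne with aluminium at the terminus, and the alanate is hydroxymethylated (C15) with retention, so only the E allylic alcohol should form.

**Step 7**
Reactants: 12 (E)-5-(tert-butyldimethylsilyloxy)-3-methylpent-2-en-1-ol
Product: 13 (2S,3S)-epoxy alcohol
Conditions: Ti(OiPr)4 (10 mol %), L-(+)-diethyl tartrate (12 mol %), t-BuOOH, 4 Å MS, CH2Cl2, −20 °C
Reagents that add atoms: tert-butyl hydroperoxide, CC(C)(C)OO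
Why: Sharpless asymmetric epoxidation, in which the L-(+)-tartrate complex delivers oxygen to the alkene face that gives the (2S,3S) epoxide and so fixes C13.

**Step 8**
Reactants: 13 (2S,3S)-epoxy alcohol
Product: 15 (3S)-5-(tert-butyldimethylsilyloxy)-3-methylpent-1-en-3-ol, via epoxy iodide 14 (not isolated)
Conditions: PPh3, I2, imidazole, THF, 0 °C; then Zn, AcOH, 0 → 23 °C
Reagents that add atoms: none
Why: Appel-type iodination followed by zinc-induced reductive elimination (iodide leaves, the C14-O bond breaks) unveils the vinyl carbinol, and because the C13-O bond is never broken the S configuration at C13 is kept.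

**Step 9**
Reactants: 15 (3S)-5-(tert-butyldimethylsilyloxy)-3-methylpent-1-en-3-ol
Product: 16 (3S)-3-methylpent-4-ene-1,3-diol
Conditions: TBAF, THF, 23 °C
Reagents that add atoms: none
Why: Fluoride-induced desilylation frees the primary hydroxyl group and nothing else in the molecule responds.

**Step 10**
Reactants: 16 (3S)-3-methylpent-4-ene-1,3-diol
Product: 17 (3S)-5-iodo-3-methylpent-1-en-3-ol
Conditions: PPh3, I2, imidazole, CH2Cl2, 0 °C
Reagents that add atoms: iodine, [I][I]
Why: Appel-type iodination is selective for the primary hydroxyl group because the tertiary allylic one is too hindered to form the alkoxyphosphonium salt.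

**Step 11**
Reactants: 17 (3S)-5-iodo-3-methylpent-1-en-3-ol
Product: 18 (3S)-5-iodo-3-methyl-3-(triethylsilyloxy)pent-1-ene
Conditions: TESOTf, 2,6-lutidine, CH2Cl2, −78 → 0 °C
Reagents that add atoms: triethylsilyl trifluoromethanesulfonate, CC[Si](CC)(CC)OS(=O)(=O)C(F)(F)F
Why: Silylation with a silyl triflate and a hindered base covers the tertiary alcohol without displacing the iodide.

**Step 12**
Reactants: 7 (5R)-2,5-dimethylcyclohex-2-en-1-one; 18 (3S)-5-iodo-3-methyl-3-(triethylsilyloxy)pent-1-ene
Product: 20 C9-monoalkylated enone (both C9 epimers), via lithium dienolate 19 (not isolated)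
Conditions: LiN(i-Pr)2, THF, −78 °C; 18, DMPU, −78 → −10 °C
Reagents that add atoms: none
Why: Kinetic deprotonation at the alpha-prime carbon (C9) gives the cross-conjugated dienolate, whose SN2 alkylation by the primary iodide joins C9 to C11; the C9 epimers converge in step 13.

**Step 13**
Reactants: 20 C9-monoalkylated enone; 21 1-bromobut-2-yne
Product: 23 C9-dialkylated enone (but-2-ynyl group trans to Me17), via lithium dienolate 22 (not isolated)
Conditions: LiN(i-Pr)2, THF, −78 °C; 21, DMPU, −78 → 0 °C
Reagents that add atoms: none
Why: Second alpha-prime enolate alkylation: in the dienolate Me17 stands pseudo-axial to avoid the C9 substituent, so the reactive propargylic bromide enters from the opposite face and C20 ends up anti to Me17, which sets C9.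

**Step 14**
Reactants: 23 C9-dialkylated enone
Product: 24 C5-C6 epoxy ketone (oxygen trans to Me17)
Conditions: 30% H2O2, NaOH (cat.), MeOH, 0 °C
Reagents that add atoms: hydrogen peroxide, OO
Why: Weitz-Scheffer epoxidation in which hydroperoxide attacks C6 axially on the face anti to Me17, as is usual for 5-substituted cyclohexenones, which sets the C6-O configuration while the alkyne and the vinyl group stay inert.

**Step 15**
Reactants: 24 C5-C6 epoxy ketone
Product: 25 6-hydroxy ketone (both C5 epimers)
Conditions: SmI2, THF-MeOH, −90 °C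
Reagents that add atoms: none
Why: Divalent samarium cleaves reductively the C-O bond alpha to the ketone (C5-O) only, so the C6-O bond and its configuration are kept and C5 becomes an inconsequential CH centre.

**Step 16**
Reactants: 25 6-hydroxy ketone
Product: 26 C10 enol silane with 6-OTMS
Conditions: TMSOTf, Et3N, CH2Cl2, 0 °C
Reagents that add atoms: trimethylsilyl trifluoromethanesulfonate, C[Si](C)(C)OS(=O)(=O)C(F)(F)F
Why: Soft enolisation: C9 is quaternary, so the ketone can enolise only toward C5, and the same reagent silylates the 6-hydroxyl group.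

**Step 17**
Reactants: 26 C10 enol silane with 6-OTMS
Product: 28 bicyclic hydroxy ketone (C4-C5 closed; C3=C4 alkene; free 6-OH), via silyloxy ketone 27 (not isolated)
Conditions: [(t-Bu)2(2-biphenylyl)P]Au(NCMe)SbF6 (3 mol %), CH2Cl2-MeOH 10:1, 23 °C; then citric acid (cat.), MeOH
Reagents that add atoms: none
Why: Conia-ene-type carbocyclisation of an enol silane onto an alkyne activated by monovalent gold: the linear alkyne hanging from the axial C20 can place only its far carbon C4 under C5 (6-endo-dig, the 5-exo carbon is out of reach), the tether on the face anti to Me17 dictates the C5 configuration (C4 cis to C20 and to the C6 oxygen), and methanol with citric acid then removes the labile TMS ether while the tertiary TES ether stays.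

**Step 18**
Reactants: 28 bicyclic hydroxy ketone
Product: 29 C6,C10 diol (C10 carbinol configuration of no consequence)
Conditions: MeLi (excess), Et2O, −78 → 0 °C
Reagents that add atoms: methyllithium, [Li]C
Why: 1,2-Addition of methyllithium (C1) to the non-enolisable bridge ketone from the side of the flat C3=C4 unit, the only open face because the axial Me17 covers the ring B side; the new C10 centre is lost in step 20.

**Step 19**
Reactants: 29 C6,C10 diol
Product: 30 6-acetate with free tertiary 10-OH
Conditions: Ac2O, pyridine, DMAP (cat.), 23 °C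
Reagents that add atoms: acetic anhydride, CC(=O)OC(C)=O
Why: Acylation takes place only at the secondary equatorial 6-hydroxyl group, since the tertiary carbinol between C5 and C9 is far too hindered.

**Step 20**
Reactants: 30 6-acetate with free tertiary 10-OH
Product: 31 C10 methylene diene acetate
Conditions: SOCl2, pyridine, 0 °C
Reagents that add atoms: none
Why: Dehydration through the chlorosulfite in pyridine: C5 and C9 carry no hydrogen, so only the methyl carbon C1 can lose a proton and the exocyclic methylene is the only alkene possible.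

**Step 21**
Reactants: 31 C10 methylene diene acetate
Product: 32 exo C3-C4 epoxide
Conditions: mCPBA, CH2Cl2, 0 °C
Reagents that add atoms: 3-chloroperoxybenzoic acid, OOC(=O)c1cccc(Cl)c1
Why: Prilezhaev epoxidation picks the electron-rich trisubstituted alkene over the shielded methylene and the vinyl group, and the peracid comes from the exo face because ring B covers the endo face.

**Step 22**
Reactants: 32 exo C3-C4 epoxide
Product: 33 C3 alcohol (both C4 epimers)
Conditions: Cp2TiCl2, Mn, 1,4-cyclohexadiene, THF, 23 °C
Reagents that add atoms: none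
Why: Nugent-RajanBabu reductive epoxide opening: trivalent titanium cleaves the C4-O bond to the more substituted tertiary radical, which takes hydrogen from cyclohexadiene and leaves the oxygen on C3; both new centres are erased or corrected in step 23.

**Step 23**
Reactants: 33 C3 alcohol
Product: 35 C3 ketone with exo Me18, via ketone epimer mixture 34 (not isolated)
Conditions: Dess-Martin periodinane, CH2Cl2, 23 °C; then DBU (cat.), 23 °C
Reagents that add atoms: none
Why: Dess-Martin oxidation and base equilibration alpha to the ketone: Me18 settles exo (axial on ring C, cis to Me19), because in the other epimer the C4-Me18 bond runs parallel to the equatorial C6-OAc bond (syn-pentane contact), which sets C4.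

**Step 24**
Reactants: 35 C3 ketone with exo Me18; 36 (methoxymethyl)triphenylphosphonium chloride
Product: 38 exo C3 aldehyde, via enol ether 37 (not isolated)
Conditions: 36, KN(SiMe3)2, THF, 0 °C; 35, 0 → 23 °C; then PPTS, acetone-H2O, 40 °C
Reagents that add atoms: water, O
Why: Wittig methoxymethylenation and mild acid hydrolysis of the enol ether bring in C2 (one-carbon homologation), and the epimerisable aldehyde settles exo (equatorial) on C3 because an endo group would point into ring B at C7, which sets C3.

**Step 25**
Reactants: 38 exo C3 aldehyde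
Product: 39 exo C3 carboxylic acid
Conditions: NaClO2, NaH2PO4, 2-methylbut-2-ene, t-BuOH-H2O, 23 °C
Reagents that add atoms: sodium chlorite, [Na+].[O-]Cl=O
Why: Pinnick oxidation converts the aldehyde without epimerising C3, and the scavenger keeps hypochlorous acid away from the three alkenes.

**Step 26**
Reactants: 39 exo C3 carboxylic acid; 40 diphenyl diselenide
Product: 41 phenyl selenoester (key-step precursor)
Conditions: PBu3, CH2Cl2, 23 °C
Reagents that add atoms: none
Why: Phosphine-diselenide activation of the acid as an acyloxyphosphonium salt and capture by selenolate give the phenyl selenoester under neutral conditions, so C3 is not epimerised and the acetate and TES ether are untouched.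

**Step 27**
Reactants: 41 phenyl selenoester
Product: 44 triethylsilyl ether of the target, via acyl radical 42 (not isolated), via bridgehead radical 43 (not isolated)
Conditions: (Me3Si)3SiH (slow addition), Et3B (cat.), air, benzene (0.005 M), 40 °C
Reagents that add atoms: none
Why: The silyl radical abstracts the phenylseleno group of 41, and the nucleophilic sigma acyl radical, held exo (equatorial) on C3, reaches the C10 methylene once ring C flips from chair to boat; it bonds through C2 to the unsubstituted terminus C1, and the tertiary C10 radical then takes hydrogen from the silane, which carries the chain. The closest known reaction type is the reductive cyclisation of acyl radicals from phenyl selenoesters onto 1,1-disubstituted alkenes in the endo mode. The single new bond C1-C2 closes ring A (C1-C2-C3-C4-C5-C10) by a 6-endo-trig closure and thereby completes the bicyclo[2.2.2]octane. The one new stereocentre C10 is fixed by the cage, because the pyramidal bridgehead radical is open to the silane only from outside, which puts H10 anti to C4 and C20. Regioselectivity (C1 against 5-exo attack at C10) is secured by the two quaternary neighbours C5 and C9 and by the formation of a tertiary instead of a primary radical, and the remote C14=C15 vinyl group cannot be reached by C2. High dilution, slow silane addition and 40 °C hold back direct reduction and loss of CO from the secondary acyl radical.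

**Step 28**
Reactants: 44 triethylsilyl ether of the target
Product: 45 target CNP0281208.1
Conditions: HF·pyridine, pyridine, THF, 0 °C
Reagents that add atoms: none
Why: Buffered fluoride desilylation removes the tertiary TES ether and leaves the acetate, the ketone and the tertiary allylic alcohol intact.

**Compound list**
1 | (R)-pulegone, (5R)-5-methyl-2-(propan-2-ylidene)cyclohexan-1-one | C[C@@H]1CCC(=C(C)C)C(=O)C1 | starting material
2 | pulegone oxide, (6R)-2,2,6-trimethyl-1-oxaspiro[2.5]octan-4-one, both configurations at the spiro carbon | C[C@@H]1CCC2(OC2(C)C)C(=O)C1 | intermediate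
3 | (5R)-5-methyl-2-(phenylsulfanyl)cyclohexan-1-one, both C2 epimers | C[C@@H]1CCC(Sc2ccccc2)C(=O)C1 | intermediate
4 | sodium enolate of 3 (enolate toward the sulfur-bearing carbon) | C[C@@H]1CCC(Sc2ccccc2)=C([O-])C1.[Na+] | intermediate
5 | (5R)-2,5-dimethyl-2-(phenylsulfanyl)cyclohexan-1-one, both C2 epimers | C[C@@H]1CCC(C)(Sc2ccccc2)C(=O)C1 | intermediate
6 | (5R)-2,5-dimethyl-2-(phenylsulfinyl)cyclohexan-1-one | C[C@@H]1CCC(C)(S(=O)c2ccccc2)C(=O)C1 | intermediate
7 | (5R)-2,5-dimethylcyclohex-2-en-1-one (ring B: C10 ketone, C5=C6, Me19 on C5, Me17 on C8) | C[C@@H]1CC=C(C)C(=O)C1 | intermediate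
8 | but-3-yn-1-ol | C#CCCO | starting material
9 | tert-butyl(but-3-ynyloxy)dimethylsilane | C#CCCO[Si](C)(C)C(C)(C)C | intermediate
10 | (E)-alkenyldimethylalane from syn addition of Me-Al to 9 | C[Al](C)/C=C(\C)CCO[Si](C)(C)C(C)(C)C | intermediate
11 | lithium butyl(alkenyl)dimethylalanate | [Li+].CCCC[Al-](C)(C)/C=C(\C)CCO[Si](C)(C)C(C)(C)C | intermediate
12 | (E)-5-(tert-butyldimethylsilyloxy)-3-methylpent-2-en-1-ol | OC/C=C(\C)CCO[Si](C)(C)C(C)(C)C | intermediate
13 | [(2S,3S)-3-[2-(tert-butyldimethylsilyloxy)ethyl]-3-methyloxiran-2-yl]methanol | OC[C@@H]1O[C@@]1(C)CCO[Si](C)(C)C(C)(C)C | intermediate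
14 | iodide of 13 (CH2I in place of CH2OH, same spatial arrangement) | IC[C@@H]1O[C@@]1(C)CCO[Si](C)(C)C(C)(C)C | intermediate
15 | (3S)-5-(tert-butyldimethylsilyloxy)-3-methylpent-1-en-3-ol | C=C[C@@](C)(O)CCO[Si](C)(C)C(C)(C)C | intermediate
16 | (3S)-3-methylpent-4-ene-1,3-diol | C=C[C@@](C)(O)CCO | intermediate
17 | (3S)-5-iodo-3-methylpent-1-en-3-ol | C=C[C@@](C)(O)CCI | intermediate
18 | (3S)-5-iodo-3-methyl-3-(triethylsilyloxy)pent-1-ene (C11-C16 fragment) | C=C[C@@](C)(O[Si](CC)(CC)CC)CCI | intermediate
19 | lithium cross-conjugated dienolate of 7 (C9=C10-OLi) | C[C@@H]1CC=C(C)C(O[Li])=C1 | intermediate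
20 | (5R)-2,5-dimethyl-6-[(3S)-3-methyl-3-(triethylsilyloxy)pent-4-enyl]cyclohex-2-en-1-one, both epimers at ring C6 (= C9) | C=C[C@@](C)(O[Si](CC)(CC)CC)CCC1[C@H](C)CC=C(C)C1=O | intermediate
21 | 1-bromobut-2-yne (C20, C3, C4, C18) | CC#CCBr | starting material
22 | lithium cross-conjugated dienolate of 20 | C=C[C@@](C)(O[Si](CC)(CC)CC)CCC1=C(O[Li])C(C)=CC[C@H]1C | intermediate
23 | enone with quaternary C9: but-2-ynyl group trans to Me17, C11-C16 chain cis to Me17 | C=C[C@@](C)(O[Si](CC)(CC)CC)CC[C@]1(CC#CC)[C@H](C)CC=C(C)C1=O | intermediate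
24 | C5-C6 epoxide of 23, oxirane oxygen trans to Me17 and cis to the but-2-ynyl group | C=C[C@@](C)(O[Si](CC)(CC)CC)CC[C@]1(CC#CC)[C@H](C)C[C@H]2O[C@@]2(C)C1=O | intermediate
25 | 6-hydroxy ketone, OH trans to Me17, both C5 epimers | C=C[C@@](C)(O[Si](CC)(CC)CC)CC[C@]1(CC#CC)[C@H](C)C[C@@H](O)C(C)C1=O | intermediate
26 | trimethylsilyl enol ether (C5=C10) with 6-OTMS | C=C[C@@](C)(O[Si](CC)(CC)CC)CC[C@]1(CC#CC)[C@H](C)C[C@@H](O[Si](C)(C)C)C(C)=C1O[Si](C)(C)C | intermediate
27 | bicyclo[3.3.1]nonenone: bridgeheads C5 (Me19) and C9 (chain), C10 ketone bridge, C3=C4 with Me18 on C4, equatorial 6-OTMS, axial Me17 | C=C[C@@](C)(O[Si](CC)(CC)CC)CC[C@@]12CC=C(C)[C@@](C)(C1=O)[C@H](O[Si](C)(C)C)C[C@H]2C | intermediate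
28 | as 27 with free equatorial 6-OH | C=C[C@@](C)(O[Si](CC)(CC)CC)CC[C@@]12CC=C(C)[C@@](C)(C1=O)[C@H](O)C[C@H]2C | intermediate
29 | diol: C10 now C(OH)CH3 (C1 as methyl, C10 configuration not defined), 6-OH | C=C[C@@](C)(O[Si](CC)(CC)CC)CC[C@@]12CC=C(C)[C@@](C)(C1(C)O)[C@H](O)C[C@H]2C | intermediate
30 | 6-acetate of 29 with free tertiary 10-OH | C=C[C@@](C)(O[Si](CC)(CC)CC)CC[C@@]12CC=C(C)[C@@](C)(C1(C)O)[C@H](OC(C)=O)C[C@H]2C | intermediate
31 | bicyclo[3.3.1]nonene with C10=C1H2 methylene, C3=C4 alkene, 6-OAc | C=C[C@@](C)(O[Si](CC)(CC)CC)CC[C@@]12CC=C(C)[C@@](C)(C1=C)[C@H](OC(C)=O)C[C@H]2C | intermediate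
32 | exo C3-C4 epoxide of 31 | C=C[C@@](C)(O[Si](CC)(CC)CC)CC[C@@]12C[C@H]3O[C@@]3(C)[C@@](C)(C1=C)[C@H](OC(C)=O)C[C@H]2C | intermediate
33 | exo C3 alcohol, C4 CHMe18 as epimer mixture | C=C[C@@](C)(O[Si](CC)(CC)CC)CC[C@@]12C[C@@H](O)C(C)[C@@](C)(C1=C)[C@H](OC(C)=O)C[C@H]2C | intermediate
34 | C3 ketone, C4 epimer mixture | C=C[C@@](C)(O[Si](CC)(CC)CC)CC[C@@]12CC(=O)C(C)[C@@](C)(C1=C)[C@H](OC(C)=O)C[C@H]2C | intermediate
35 | C3 ketone with Me18 exo (cis to Me19) | C=C[C@@](C)(O[Si](CC)(CC)CC)CC[C@@]12CC(=O)[C@@H](C)[C@@](C)(C1=C)[C@H](OC(C)=O)C[C@H]2C | intermediate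
36 | (methoxymethyl)triphenylphosphonium chloride (source of C2) | COC[P+](c1ccccc1)(c1ccccc1)c1ccccc1.[Cl-] | starting material
37 | C3 methoxymethylidene enol ether (E/Z mixture) | C=C[C@@](C)(O[Si](CC)(CC)CC)CC[C@@]12CC(=COC)[C@@H](C)[C@@](C)(C1=C)[C@H](OC(C)=O)C[C@H]2C | intermediate
38 | exo C3 carbaldehyde, cis to Me18 | C=C[C@@](C)(O[Si](CC)(CC)CC)CC[C@@]12C[C@@H](C=O)[C@@H](C)[C@@](C)(C1=C)[C@H](OC(C)=O)C[C@H]2C | intermediate
39 | exo C3 carboxylic acid | C=C[C@@](C)(O[Si](CC)(CC)CC)CC[C@@]12C[C@@H](C(=O)O)[C@@H](C)[C@@](C)(C1=C)[C@H](OC(C)=O)C[C@H]2C | intermediate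
40 | diphenyl diselenide | c1ccc(cc1)[Se][Se]c1ccccc1 | starting material
41 | bicyclo[3.3.1]nonane with C10 methylene, exo C3 phenyl selenoester, 6-OAc and 13-OTES chain | C=C[C@@](C)(O[Si](CC)(CC)CC)CC[C@@]12C[C@@H](C(=O)[Se]c3ccccc3)[C@@H](C)[C@@](C)(C1=C)[C@H](OC(C)=O)C[C@H]2C | intermediate
42 | C2 acyl radical from 41 | C=C[C@@](C)(O[Si](CC)(CC)CC)CC[C@@]12C[C@@H]([C]=O)[C@@H](C)[C@@](C)(C1=C)[C@H](OC(C)=O)C[C@H]2C | intermediate
43 | C10 bridgehead radical after C1-C2 bond formation | C=C[C@@](C)(O[Si](CC)(CC)CC)CC[C@@]12C[C@H]3C(=O)C[C]1[C@](C)([C@@H]3C)[C@H](OC(C)=O)C[C@H]2C | intermediate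
44 | triethylsilyl ether of the target | C=C[C@@](C)(O[Si](CC)(CC)CC)CC[C@@]12C[C@H]3C(=O)C[C@@H]1[C@](C)([C@@H]3C)[C@H](OC(C)=O)C[C@H]2C | intermediate
45 | CNP0281208.1 | C=C[C@@](C)(O)CC[C@@]12C[C@H]3C(=O)C[C@@H]1[C@](C)([C@@H]3C)[C@H](OC(C)=O)C[C@H]2C | target

**Step count:** 28 steps in total. The longest linear sequence is 24 steps (steps 5-11, then 12-28, from but-3-yn-1-ol). The pulegone branch (steps 1-4) runs in parallel.

**Steps most likely to fail**

Step 27 (key step). The chair-to-boat flip of ring C may be slow compared with hydrogen transfer from the silane to the acyl radical or with loss of CO. Simple reduction or decarbonylation would then outrun the closure. The fallback sets out from aldehyde 38 and comes back at 44.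
- It is a thiol-catalysed radical-chain hydroacylation (polarity-reversal catalysis) with tert-dodecanethiol (cat.) and 2,2'-azobis(isobutyronitrile) in dioxane at 60 °C.
- The thiyl radical takes the aldehyde hydrogen and gives the same acyl radical 42.
- No stoichiometric hydride is present, and reduction of 42 merely returns 38. The radical is therefore formed again until it cyclises.
- Radical 43 is quenched by the thiol. No new compound is made.

Step 17. Methanol may protodesilylate the crowded enol silane before the C4-C5 bond forms, because C5 has to bond on the face that also carries the C6 oxygen. The fallback sets out from 26 and comes back at 27.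
- It is a stoichiometric carbomercuration in an aprotic medium (HgCl2, HN(SiMe3)2, CH2Cl2, 23 °C), so that no proton source is present during ring closure.
- The divalent mercury salt activates the alkyne and the closure gives the C3 vinylmercury chloride F1.
- F1 is then demercurated with NaBH4 in aqueous NaOH-THF to give 27.

Step 18. Shielding of C10 by C5 and C9 may slow the addition so much that retro-aldol cleavage of the C5-C6 bond in the lithium C6 alkoxide competes. The fallback sets out from 27 (isolated by leaving out the citric acid treatment) and comes back at 31.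
- Direct carbonyl methylenation with the titanium methylidene from Cp2TiMe2 (toluene, 70 °C) avoids both the alkoxide and a tetrahedral C10. It gives the silyl ether diene F2.
- Citric acid in MeOH frees the alcohol F3.
- Ac2O, pyridine and DMAP convert F3 into 31.

**Further compounds**
F0 | step 27 | none | none
F1 | step 17 | C3 vinylmercury chloride of the bicyclic silyloxy ketone | C=C[C@@](C)(O[Si](CC)(CC)CC)CC[C@@]12CC([Hg]Cl)=C(C)[C@@](C)(C1=O)[C@H](O[Si](C)(C)C)C[C@H]2C
F2 | step 18 | C10 methylene diene with 6-OTMS | C=C[C@@](C)(O[Si](CC)(CC)CC)CC[C@@]12CC=C(C)[C@@](C)(C1=C)[C@H](O[Si](C)(C)C)C[C@H]2C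
F3 | step 18 | C10 methylene diene with free 6-OH | C=C[C@@](C)(O[Si](CC)(CC)CC)CC[C@@]12CC=C(C)[C@@](C)(C1=C)[C@H](O)C[C@H]2C
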